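The runs are simulated for substances that don't exist; scatter was added.

The ratio of the isomer plateaus, 7.68% of the charge in the south-west run (mean from 2.50 h on) over 4.98% in the north run, is 1.54, and the charges stand at 1.50 the other way round. Isomer looks like a fixed concentration, not a fixed share.

| flask | substrate | remark | time |
|---|---|---|---|
| south-west | 0.20 M | run made earlier |  |
| north | 0.30 M | run made earlier |  |
| flask | 0.40 M |  | 10 h |

- south-west (time / h: target / %, isomer of the product / %): 0.833: 79.9, 9.1; 2.50: 84.5, 7.8; 4.00: 84.3, 8.8; 6.00: 84.9, 7.4; 10.0: 84.0, 6.2; 12.0: 84.4, 8.2
- north (time / h: target / %, isomer of the product / %): 2.00: 90.5, 5.7; 4.00: 89.6, 4.3; 6.00: 88.7, 5.2; 8.00: 89.5, 4.1; 10.0: 90.6, 4.9; 12.0: 90.6, 5.7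

(scatter of a reading: 1 percentage point)

- a reading or a percentage of target counts all its forms, free or not

* share of target in target plus isomer of the product at 5.0 s
* share of target in target plus isomer of the product at 10 h

Readings scatter, so we doubt this first. But a fixed share would put the two means level, and they lie 2.7 percentage points apart, more than the 0.61 points scatter of that difference. So we name the standing isomer concentration, the [isomer] shared by both runs, and read it as 15.2 mM. The same reckoning for all that is not target gives a standing loss of 30.7 mM.

Why would a concentration stand still? Suppose target falls out as crystals and treat that fast step as balanced: dissolved [target] then stands at a fixed solubility, what is in equilibrium with it stands fixed too, and extra charge goes to solid. The objection is that 0.40 M lies beyond both charges. Yet more charge should mean more solid, so we keep the rule and reckon for the flask a share of 96.0% at 10 h. At 5.0 s the rule gives nothing: the readings begin at 0.833 h, much later, and that early share belongs to kinetic, not thermodynamic, control, so we name no number.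

The forecast gives 30% and 96.1%, holding that something “consumes a fixed amount of substrate”.

The flask gives 72.5% and 96.3%.

    substrate ⇌ target (K = 1.50, k = 0.371 /min)
    substrate ⇌ isomer of the product (K = 3.70, k = 0.138 /min)
    target ⇌ isomer of the product (k = 0.104 /min)
    substrate ⇌ dormant form (K = 3.07, k = 0.205 /min)
    substrate → decomposition product (k = 5.43 × 10⁻⁴ /min)
    crystals ⇌ target, rate k6*(cs6 - [target]) while solid is left; crystals form when [target] > cs6 (solubility = 5.80 mM, k = 6.55 /min)

In the flask, at the start, the forward rates of substrate into target and into isomer stand at 2.7 to one, which as a share is 73.0%. In the neighbour flask charged with 0.16 M, the same reckoning gives a share of 89.5%, and that flask shows 90.0%.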